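**Retrosynthetic overview**
1. Feature: the strategy rests on the tetrasubstituted C3=C4 double bond of the furan-2,5-dione ring. C3 carries the 14-acetoxytetradecyl chain and C4 the methyl group. Each alkene carbon is α to one ring carbonyl (C2, C5), so both can first exist as acidic sp3 carbons joined by a removable SO2 bridge.
2. Target ⇒ O-acetylation and exchange of the ring oxygen for N-benzyl ⇒ N-benzyl-3-alkyl-4-methylmaleimide.
3. Maleimide C3=C4 ⇒ Ramberg–Bäcklund ring contraction ⇒ six-membered 2-alkyl-6-methylthiomorpholine-3,5-dione 1,1-dioxide (C–SO2–C in place of C=C).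
4. Six-membered ring ⇒ S-oxidation, imide N–C(O) closure and SN2 C–S bond formation ⇒ N-benzyl-2-bromoamide of 16-acetoxyhexadecanoic acid plus 2-sulfanylpropanoic acid. C1 and C2 of the C16 acid become ring carbonyl and ring carbon, and C3–C16 become the chain.
5. Ring order: thiomorpholinedione (six-membered, step 4) → transient thiirane dioxide fused to a pyrrolidinedione, then maleimide (five-membered, step 6) → furandione (step 7).

Key step: step 6

Remark: the target has no stereocentre and its only C=C bond is locked cis in the ring, so there is no enantiomer to select. Racemic 2-sulfanylpropanoic acid is used, and all sp3 centres made on the way are carried as mixtures and erased in step 6.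

**Step 1**
Reactants: 1 16-hydroxyhexadecanoic acid
Product: 2 16-acetoxyhexadecanoic acid
Conditions: Ac2O, pyridine, cat. DMAP, CH2Cl2, rt; then H2O
Reagents that add atoms: acetic anhydride CC(=O)OC(C)=O
Why: DMAP-catalysed O-acetylation of a primary alcohol, in which any mixed anhydride formed at the carboxyl group is hydrolysed in the aqueous quench and the acetate masks the hydroxyl against SOCl2 in step 2.

**Step 2**
Reactants: 2 16-acetoxyhexadecanoic acid; 3 benzylamine
Product: 6 bromo amide 16-(benzylamino)-15-bromo-16-oxohexadecyl acetate (racemic), via acyl chloride 4 (not isolated), via bromo acyl chloride 5 (not isolated)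
Conditions: SOCl2, ClCH2CH2Cl, 70 °C; NBS, cat. HBr, reflux, dark; evaporate, filter; then 3, Et3N, CH2Cl2, 0 °C
Reagents that add atoms: N-bromosuccinimide O=C1CCC(=O)N1Br; thionyl chloride O=S(Cl)Cl (chlorine only in 4 and 5); benzylamine 3 NCc1ccccc1
Why: Hell–Volhard–Zelinsky-type α-bromination in its acyl chloride/NBS form (only the acyl chloride enolises, so the acetate methyl and the chain stay untouched) followed by Schotten–Baumann-type N-acylation, where the acyl chloride of 5 reacts with the amine far faster than the secondary bromide, and the new C–Br centre is racemic and is erased in step 6.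

**Step 3**
Reactants: 6 bromo amide; 7 2-sulfanylpropanoic acid (racemic)
Product: 8 2-{[16-acetoxy-1-(benzylamino)-1-oxohexadecan-2-yl]sulfanyl}propanoic acid (diastereomer mixture)
Conditions: Et3N (2.2 equiv), THF, 0 °C → rt, N2; 1 M HCl work-up
Reagents that add atoms: 2-sulfanylpropanoic acid 7 CC(S)C(O)=O
Why: SN2 thioether formation at an α-bromo amide, in which the soft thiolate outruns the carboxylate of 7, the amine base leaves the acetate alone, and the two unselectively set centres do not matter because both are erased later.

**Step 4**
Reactants: 8 thioether amide acid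
Product: 10 imide 14-(4-benzyl-6-methyl-3,5-dioxothiomorpholin-2-yl)tetradecyl acetate (diastereomer mixture), via mixed anhydride 9 (not isolated)
Conditions: Ac2O, cat. NaOAc, toluene, 90 °C
Reagents that add atoms: acetic anhydride CC(=O)OC(C)=O (acetyl only in 9)
Why: Classical amic acid cyclodehydration, in which the carboxyl group is activated as mixed anhydride 9 and acylates the amide nitrogen in a 6-exo-trig closure (any isoimide is isomerised by acetate), and the medium can only preserve the acetate ester.

**Step 5**
Reactants: 10 imide sulfide
Product: 12 sulfone 14-(4-benzyl-6-methyl-1,1,3,5-tetraoxothiomorpholin-2-yl)tetradecyl acetate (diastereomer mixture), via sulfoxide 11 (not isolated)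
Conditions: mCPBA (3 equiv), CH2Cl2, 0 °C → rt; Na2SO3 then brief cold NaHCO3 wash
Reagents that add atoms: 3-chloroperoxybenzoic acid OOC(=O)c1cccc(Cl)c1
Why: Peracid oxidation of a sulfide through the sulfoxide to the sulfone, with excess oxidant to carry the electron-poor sulfoxide 11 on, no other oxidisable group in the molecule, and a temperature at or below rt to suppress thermal syn-elimination of 11.

**Step 6**
Reactants: 12 sulfone
Product: 15 maleimide 14-(1-benzyl-4-methyl-2,5-dioxo-2,5-dihydro-1H-pyrrol-3-yl)tetradecyl acetate, via bromo sulfone 13 (not isolated), via episulfone 14 (not isolated)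
Conditions: DBU (2.3 equiv), BrCl2C–CCl2Br (1.0 equiv, slow addition), dry CH2Cl2, −20 °C → rt, N2 purge
Reagents that add atoms: 1,2-dibromotetrachloroethane BrC(Cl)(Cl)C(Cl)(Cl)Br (bromine only in 13)
Why: Proposed new method: DBU removes one of the two ring C–H protons that sit between the sulfonyl group and an imide carbonyl, the carbanion abstracts Br+ from BrCl2C–CCl2Br (which fragments irreversibly to tetrachloroethene and bromide) to give 13, a second equivalent of DBU deprotonates the other α-carbon, this carbanion displaces bromide across sulfur to forge the C2–C6 bond (thiomorpholine numbering) in episulfone 14, and cheletropic loss of SO2 unveils the C3=C4 double bond of 15. The closest known reaction type is the Ramberg–Bäcklund reaction with in-situ halogenation, established for the thiane 1,1-dioxide to cyclopentene contraction, for tetrasubstituted alkenes from di-sec-alkyl sulfones and for halides on ester-bearing α-carbons, whereas a sulfone whose two α-carbons both belong to an imide, so that nucleophile and electrophile are both carbonyl-stabilised, has not been shown; the Bingel cyclopropanation (DBU with a Br+ donor, stabilised carbanion closing on a doubly activated tertiary C–Br) and the Favorskii contraction of 2-halocyclohexanones (enolate closing across one atom of a six-membered ring) support the feasibility of that closure. The bond-forming event is a single 3-exo-tet closure that creates the thiirane 1,1-dioxide ring and, with the same bond, the five-membered pyrrolidine-2,5-dione ring of the 3-aza-6-thiabicyclo[3.1.0]hexane 14, and it requires the envelope conformer with sulfur as the flap and C–Br pseudo-equatorial so that the carbanion lobe meets the rear of the C–Br bond. No stereocentre survives, since the centres of 12, 13 and 14 are all erased, so every diastereomer of 12 and either site of bromination converge on 15, and because both alkene carbons stay tied through the imide only the cis geometry is possible. The step needs monobromination and closure faster than a second bromination, than E2 loss of HBr toward the methyl group or the chain CH2 and than opening of the imide: each α-carbon bears only one hydrogen so no geminal dihalide can form, the bromine donor is added slowly in one equivalent to the preformed anion, bromine exchange among the acidic sites is reversible while only the anion of the monobromide has an irreversible exit, and bromide is preferred to chloride as leaving group because the nucleophile is weak and the carbon tertiary. The non-nucleophilic amidine base in dry CH2Cl2 leaves the acetate, the imide and the tetrasubstituted maleimide product intact.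

**Step 7**
Reactants: 15 maleimide
Product: 17 3-(14-hydroxytetradecyl)-4-methylfuran-2,5-dione, via maleamic acid 16 (not isolated)
Conditions: KOH, H2O–MeOH–THF, reflux; then 6 M HCl, pH 1, rt
Reagents that add atoms: potassium hydroxide [K+].[OH-] (one oxygen of the anhydride)
Why: Imide saponification followed by acid-triggered anhydride formation, in which hydroxide opens the imide and cleaves the acetate and, on acidification, the dialkylmaleamic acid 16 expels benzylamine through neighbouring carboxyl participation because dialkylmaleic acid derivatives collapse spontaneously to the cyclic anhydride.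

**Step 8**
Reactants: 17 hydroxy anhydride
Product: 18 Aspergillus acid E, 14-(4-methyl-2,5-dioxo-2,5-dihydrofuran-3-yl)tetradecyl acetate
Conditions: Ac2O, pyridine, rt; dilute HCl work-up
Reagents that add atoms: acetic anhydride CC(=O)OC(C)=O
Why: Standard O-acetylation of the primary alcohol, tolerated by the dialkylmaleic anhydride ring, which re-closes by itself on acidic work-up if it is transiently opened.

**Compound list**
1 | 16-hydroxyhexadecanoic acid | OCCCCCCCCCCCCCCCC(O)=O | starting material
2 | 16-acetoxyhexadecanoic acid | CC(=O)OCCCCCCCCCCCCCCCC(O)=O | intermediate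
3 | benzylamine | NCc1ccccc1 | starting material
4 | 16-acetoxyhexadecanoyl chloride | CC(=O)OCCCCCCCCCCCCCCCC(Cl)=O | intermediate (not isolated)
5 | 16-acetoxy-2-bromohexadecanoyl chloride (racemic) | CC(=O)OCCCCCCCCCCCCCCC(Br)C(Cl)=O | intermediate (not isolated)
6 | 16-(benzylamino)-15-bromo-16-oxohexadecyl acetate (racemic) | CC(=O)OCCCCCCCCCCCCCCC(Br)C(=O)NCc1ccccc1 | intermediate
7 | 2-sulfanylpropanoic acid (racemic) | CC(S)C(O)=O | starting material
8 | 2-{[16-acetoxy-1-(benzylamino)-1-oxohexadecan-2-yl]sulfanyl}propanoic acid (diastereomer mixture) | CC(=O)OCCCCCCCCCCCCCCC(SC(C)C(O)=O)C(=O)NCc1ccccc1 | intermediate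
9 | acetic 2-{[16-acetoxy-1-(benzylamino)-1-oxohexadecan-2-yl]sulfanyl}propanoic anhydride | CC(=O)OCCCCCCCCCCCCCCC(SC(C)C(=O)OC(C)=O)C(=O)NCc1ccccc1 | intermediate (not isolated)
10 | 14-(4-benzyl-6-methyl-3,5-dioxothiomorpholin-2-yl)tetradecyl acetate (diastereomer mixture) | CC1C(=O)N(Cc2ccccc2)C(=O)C(CCCCCCCCCCCCCCOC(C)=O)S1 | intermediate
11 | 14-(4-benzyl-6-methyl-1,3,5-trioxothiomorpholin-2-yl)tetradecyl acetate (sulfoxide, isomer mixture) | CC1C(=O)N(Cc2ccccc2)C(=O)C(CCCCCCCCCCCCCCOC(C)=O)S1=O | intermediate (not isolated)
12 | 14-(4-benzyl-6-methyl-1,1,3,5-tetraoxothiomorpholin-2-yl)tetradecyl acetate (diastereomer mixture) | CC1C(=O)N(Cc2ccccc2)C(=O)C(CCCCCCCCCCCCCCOC(C)=O)S1(=O)=O | intermediate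
13 | 14-(4-benzyl-6-bromo-6-methyl-1,1,3,5-tetraoxothiomorpholin-2-yl)tetradecyl acetate (drawn brominated at the methyl-bearing carbon; the regioisomer serves equally) | CC1(Br)C(=O)N(Cc2ccccc2)C(=O)C(CCCCCCCCCCCCCCOC(C)=O)S1(=O)=O | intermediate (not isolated)
14 | 14-(3-benzyl-5-methyl-2,4,6,6-tetraoxo-6-thia-3-azabicyclo[3.1.0]hexan-1-yl)tetradecyl acetate (cis-fused by necessity, racemic) | CC12C(=O)N(Cc3ccccc3)C(=O)C1(CCCCCCCCCCCCCCOC(C)=O)S2(=O)=O | intermediate (not isolated)
15 | 14-(1-benzyl-4-methyl-2,5-dioxo-2,5-dihydro-1H-pyrrol-3-yl)tetradecyl acetate | CC1=C(CCCCCCCCCCCCCCOC(C)=O)C(=O)N(Cc2ccccc2)C1=O | intermediate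
16 | (Z)-3-(benzylcarbamoyl)-17-hydroxy-2-methylheptadec-2-enoic acid (one regioisomer drawn; the other collapses to the same anhydride) | OC(=O)/C(C)=C(/CCCCCCCCCCCCCCO)C(=O)NCc1ccccc1 | intermediate (not isolated)
17 | 3-(14-hydroxytetradecyl)-4-methylfuran-2,5-dione | OCCCCCCCCCCCCCCC1=C(C)C(=O)OC1=O | intermediate
18 | Aspergillus acid E, 14-(4-methyl-2,5-dioxo-2,5-dihydrofuran-3-yl)tetradecyl acetate | CC(=O)OCCCCCCCCCCCCCCC1=C(C)C(=O)OC1=O | target

**Total step count:** 8. **Longest linear sequence:** 8 (from 1).

**Steps most likely to fail**

1. Step 6 (bears the label "Proposed new method:").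
   - Risk: the doubly stabilised carbanion may be too weak a nucleophile to close on the tertiary C–Br. Bromine would then only be shuttled between acidic sites, HBr would be lost toward the methyl group or the chain, or the activated imide would be opened.
   - Fallback: known chemistry, the condensation of an imidazopyridinium salt with maleic anhydride that gives alkylmethylmaleic anhydrides. It sets out from crude 5 and comes back at 18.
   - Acylation of 2-aminopyridine with 5 (Et3N, Et2O, 0 °C) should give 15-bromo-16-oxo-16-(pyridin-2-ylamino)hexadecyl acetate F1.
   - Heating F1 in t-BuOH closes the pyridine nitrogen onto the C–Br carbon and should give 3-(14-acetoxytetradecyl)-2-oxo-2,3-dihydro-1H-imidazo[1,2-a]pyridin-4-ium bromide F2.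
   - Heating F2 with maleic anhydride and NaOAc in AcOH brings about Michael addition of the ylide carbon, release of 2-aminopyridine and decarboxylation. This should deliver 18 directly with the acetate retained.

2. Step 5.
   - Risk: the oxidation may stall at the sulfoxide, because sulfur between two imide carbonyls is electron-poor. The sulfoxide may also undergo thermal syn-elimination toward the chain, and the activated imide may be opened hydrolytically during the basic wash.
   - Fallback: it sets out from 8 and comes back at 12 by inverting the order of oxidation and ring closure.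
   - The open-chain thioether 8 is oxidised with H2O2 and cat. Na2WO4 (EtOAc–H2O, rt). No labile ring is present at this stage, and the product should be 2-{[16-acetoxy-1-(benzylamino)-1-oxohexadecan-2-yl]sulfonyl}propanoic acid F3.
   - Cyclodehydration of F3 with Ac2O at 60–70 °C, without added base to avoid decarboxylation, should close the imide to 12. The sulfone imide then only meets an anhydrous, non-nucleophilic medium.

3. Step 2.
   - Risk: the acetate may be lost to hot HCl/HBr, radical bromination may occur along the chain, or enolisation may be incomplete so that unbrominated amide is carried forward.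
   - Fallback: it avoids α-bromination of the long-chain acid altogether by alkylating a preformed ring. It sets out from 7 and 3 and comes back at 12.
   - S-alkylation of 7 with bromoacetic acid (aq. NaOH) should give 2-[(carboxymethyl)sulfanyl]propanoic acid F4.
   - Thermal condensation of F4 with 3 (xylene, Dean–Stark) should give 4-benzyl-2-methylthiomorpholine-3,5-dione F5.
   - Oxidation of F5 with mCPBA should give 4-benzyl-2-methylthiomorpholine-3,5-dione 1,1-dioxide F6.
   - Separately, 1,14-tetradecanediol is monobrominated (48 % HBr, toluene, reflux) to 14-bromotetradecan-1-ol F7, which is acetylated (Ac2O, pyridine) to 14-bromotetradecyl acetate F8.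
   - C-alkylation of F6 with F8 (K2CO3, DMF, rt to 50 °C) should take place at the unsubstituted ring CH2, the more acidic and less hindered site, and give 12.

**Further compounds**
F1 | step 6 | 15-bromo-16-oxo-16-(pyridin-2-ylamino)hexadecyl acetate (racemic) | CC(=O)OCCCCCCCCCCCCCCC(Br)C(=O)Nc1ccccn1
F2 | step 6 | 3-(14-acetoxytetradecyl)-2-oxo-2,3-dihydro-1H-imidazo[1,2-a]pyridin-4-ium bromide (racemic) | CC(=O)OCCCCCCCCCCCCCCC1C(=O)NC2=CC=CC=[N+]12.[Br-]
F3 | step 5 | 2-{[16-acetoxy-1-(benzylamino)-1-oxohexadecan-2-yl]sulfonyl}propanoic acid (diastereomer mixture) | CC(=O)OCCCCCCCCCCCCCCC(C(=O)NCc1ccccc1)S(=O)(=O)C(C)C(O)=O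
F4 | step 2 | 2-[(carboxymethyl)sulfanyl]propanoic acid (racemic) | CC(SCC(O)=O)C(O)=O
F5 | step 2 | 4-benzyl-2-methylthiomorpholine-3,5-dione (racemic) | CC1SCC(=O)N(Cc2ccccc2)C1=O
F6 | step 2 | 4-benzyl-2-methylthiomorpholine-3,5-dione 1,1-dioxide (racemic) | CC1C(=O)N(Cc2ccccc2)C(=O)CS1(=O)=O
F7 | step 2 | 14-bromotetradecan-1-ol | OCCCCCCCCCCCCCCBr
F8 | step 2 | 14-bromotetradecyl acetate | CC(=O)OCCCCCCCCCCCCCCBr
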